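**Conventions.** Germacrane numbering is used for all ring compounds: ring carbons C1–C10, C11–C13 on C7 (C12 lactone carbonyl, C13 exocyclic methylene), C14 the ester carbon on C10, C15 the CH2O carbon on C4. α is the face of H7, β the face of the C7–C11 bond.

**Assumption.** The 1(10)E,4E descriptors of the target correspond to ring-cis double bonds (C2 cis to C9, C3 cis to C6). The proposal keeps metathesis at C8=C9 as the ring-forming step but replaces a direct β-face dihydroxylation by an α-face dihydroxylation followed by inversion at C9 and C8, for the reason given under "The problem".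

## The problem

The target is a ten-membered carbocycle with a trans-fused α-methylene-γ-lactone across C6–C7. It carries two trisubstituted ring-cis olefins (C1=C10 with the C14 methyl ester, C4=C5 with C15H2OH) and four contiguous stereocentres, C6 to C9. C6 can be bought, and it controls C7 by anti addition to a butenolide. C8 and C9 carry cis oxygens that are also cis to the C7–C11 bond. In a ring-cis C8=C9 olefin with H7 eclipsing the double bond (allylic 1,3-strain) and the trans lactone fixing the C5–C6–C7–C8 dihedral, C6 and the C4=C5 bond lie on the inner face. An external syn addition therefore delivers both oxygens α, and the 8β,9β pattern has to be reached by inversion at both centres. The two oxygens must also be told apart: acetate at the allylic C9, which sits next to the enoate and is prone to SN2′ attack, and methacrylate at C8. Fragile features are the exocyclic methylene (a Michael acceptor that must be in place before any acetate, since it is installed by enolate chemistry), the methacrylate, cis-vicinal esters that migrate under base, a lactone that can move from O6 to O8, and ring olefins that face each other closely enough for transannular reactions with electrophiles. The feature that enables the key step is that C8–C9 is the only ring bond whose two carbons can each be the inner carbon of a monosubstituted vinyl group (on C7 and on C10). The cis-diol is the retron of a ring-cis C8=C9 olefin, so the ring can be closed there by metathesis with loss of ethylene.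

## Retrosynthesis

**C15 silyl ether and C8 ester.** Target 30 is cut at the O–Si bond and at the O–acyl bond of the C8 methacrylate, giving silyl ether 29 and hydroxy acetate 28. The methacrylate is the most fragile group and therefore goes on last under mild acylation. The forward steps need an acylation faster than acetyl migration and a fluoride source that spares esters.

**C8 configuration.** The 8β-alcohol 28 is traced to ketone 27 and from there to the 8α-alcohol 26. A hydride arriving from the exposed face puts the oxygen on the inner face. An SN2 displacement at C8 next to a trans acetate would invite neighbouring-group participation, so oxidation and reduction are preferred. The precursor loses one stereocentre. The forward reduction must be 1,2-selective, come from the outer face and not trigger acetyl migration.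

**C9–O and the diol.** Hydroxy acetate 26 is cut at the C9–O bond to the 8α,9α-diol 25 (Mitsunobu inversion at the allylic carbon), and 25 at both C–O bonds to tetraene 24 (syn-dihydroxylation). The syn addition sets the erythro relationship in one step, and the inversion at the more reactive allylic hydroxyl also differentiates the two oxygens. Halonium-based cis-hydroxylation on the inner face was ranked lower because cationic intermediates can be captured across the ring by C4=C5.

**C11=C13.** Tetraene 24 is cut at the exocyclic double bond to triene lactone 21. Methylenation is placed after ring closure, so that the Michael acceptor never meets the ruthenium carbene, phosphoranes or the borohydride of step 8. It is placed before any acetate, which would not survive the enolate.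

**C8=C9 (key cut).** Triene lactone 21 is opened at C8=C9 to dienoate 20, which carries a vinyl group on C7 and one on C10. Every other ring bond is either part of a trisubstituted olefin, whose geometry is better fixed on an open chain, or flanked by stereocentres. The precursor is acyclic apart from the lactone, and all its stereochemistry and olefin geometry are already in place. The forward step must close a ten-membered ring in preference to oligomers.

**C9–C10 and C1=C10.** Dienoate 20 is cut at the sp2–sp2 bond C9–C10 to (Z)-iodoenoate 18 and vinylstannane 19. Iodoenoate 18 is cut at C1=C10 to aldehyde 15 and ylide 16 (iodinated in the flask to 17). A one-step olefination with a 2-vinyl phosphonate was ranked lower because its anion is ambident and its geometry is uncertain. The iodo-ylide places the ester trans to the chain, and the coupling retains that geometry.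

**C4=C5 and the C1–C3 chain.** Aldehyde 15 comes from acetal 14, allylic alcohol 13 and enal 12. Enal 12 is cut at C4=C5 to lactone aldehyde 6 and formyl ylide 11, made from phosphonium salt 8, ethyl formate 9 and chloroacetal 7 via ylide 10. A formyl ylide is chosen over an ester ylide because the resulting enal can be reduced to the C15 alcohol without touching the lactone. It also gives the aldehyde trans to C6, which is the ring-cis arrangement.

**C7–C8.** Aldehyde 6 is traced through alcohol 5 and silyl ether 4 to butenolide 2 and vinylmagnesium bromide 3 (cut of the C7–C8 bond). Butenolide 2 is the silyl ether of commercial 1. The single purchased stereocentre (C6) sets C7.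

## Roads not taken

**Alternative 1:** The lactone O–C6 bond is cut, leading back to the ring seco-acid A1 with a methylene group at C6. In the forward step a C12 carboxyl radical would abstract the allylic C6–H through a six-membered transition state, and after oxidation of the allyl radical the carboxylate would close to lactone A2. Its merits are real. A2 already carries the exocyclic methylene and the 8β,9β-diol as an acetonide, so the configuration at C8 and C9 would have been set on an open chain. That spares the four steps the chosen plan spends on inverting both centres, and in this respect the alternative is better. Its weak points are in the key step. The allyl radical is delocalised over C4–C6, so C4=C5 geometry and O–C6 versus O–C4 closure are both at risk. Nothing but the ring decides between trans and cis lactone. Other allylic hydrogens (C2, C3) and addition of the oxygen radical to the facing olefins compete. The ten-membered ring of A1 still has to be made by some other closure. The chosen plan sets against this a ring closure and a C6/C7 relay that each rest on well-known reactivity.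

**Alternative 2:** Two ring bonds are formed (C1–C2 and C9–C10) and one is broken (C2–C9). The eight-membered silyl enol ether A3 would add methyl propiolate under ZrCl4 in a [2+2] sense, and four-electron opening of the adduct followed by hydrolysis would give the ten-membered keto enoate A4. The merits are that ring and C1=C10 enoate arise together from a smaller ring, and that C8 already carries its β-oxygen. Hydride delivery to the exposed face of the C9 ketone should then give the 9β-alcohol directly, which is better than the inversion needed at C9 in the chosen plan. The weak points are several. Enol ether formation must go towards C2 and not towards the oxygenated C8. ZrCl4 meets an allylic lactone and silyl ethers. Conrotatory opening of a cis-fused cyclobutene gives one cis and one trans ring olefin, so ring-cis C1=C10 is not secured. A4 is an alkylidene β-keto ester, prone to conjugate reduction and geometric isomerisation. A3 itself is a medium ring with a cis olefin and a trans lactone. The chosen plan fixes both trisubstituted olefins on an open chain where they cannot scramble.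

**Alternative 3:** The C2–C3 bond is cut, leading to the open-chain bis-allylic dibromide A5. Ni(CO)4 would couple the two primary allylic termini and close the ring to acetonide lactone A6. The merits are that C2–C3 is the one ring bond remote from every stereocentre, that the two halves can be made separately, and that the 8β,9β-diol is again set before cyclisation, which the chosen plan cannot match. The weak points are these. π-Allylnickel intermediates equilibrate, so the ring-cis geometry of both trisubstituted olefins is not secure. The C2 bromide is a γ-bromo enoate open to SN2′ and reduction. Coupling through the inner allyl termini would give smaller rings. Ni(CO)4 is needed stoichiometrically, is volatile and highly toxic. A6 still lacks C13. The chosen plan uses a catalytic, commercial ruthenium carbene and locks olefin geometry beforehand, but it pays for this with the late inversions at C8 and C9.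

Key step: step 13

## Route

Step 1
Reactants: 1 (S)-5-(hydroxymethyl)furan-2(5H)-one
Product: 2 (S)-5-{[tert-butyl(diphenyl)silyl]oxymethyl}furan-2(5H)-one
Conditions: TBDPSCl, imidazole, DMF, 0 °C to rt
Reagents that add atoms: tert-butyl(chloro)diphenylsilane, CC(C)(C)[Si](Cl)(c1ccccc1)c1ccccc1
Why: Silylation of a primary alcohol; imidazole is too weak a base to enolise the butenolide, so the stereocentre is kept, and the bulky ether shields one face for step 2.

Step 2
Reactants: 2 (S)-5-{[tert-butyl(diphenyl)silyl]oxymethyl}furan-2(5H)-one; 3 vinylmagnesium bromide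
Product: 4 (4R,5S)-5-{[tert-butyl(diphenyl)silyl]oxymethyl}-4-ethenyloxolan-2-one
Conditions: CH2=CHMgBr, CuBr·SMe2, THF, −78 °C; aq NH4Cl
Reagents that add atoms: vinylmagnesium bromide (3), C=C[Mg]Br
Why: Conjugate addition of the cuprate (CH2=CH)2CuMgBr to the butenolide; the vinyl group enters anti to the silyloxymethyl group, which sets C7 trans to C6 (1,2-induction).

Step 3
Reactants: 4 (4R,5S)-5-{[tert-butyl(diphenyl)silyl]oxymethyl}-4-ethenyloxolan-2-one
Product: 5 (4R,5S)-4-ethenyl-5-(hydroxymethyl)oxolan-2-one
Conditions: HF·pyridine, THF, 0 °C to rt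
Reagents that add atoms: none
Why: Fluoride cleavage of the silyl ether under weakly acidic conditions; lactone and vinyl group are inert and the five-membered lactone is favoured over ring expansion.

Step 4
Reactants: 5 (4R,5S)-4-ethenyl-5-(hydroxymethyl)oxolan-2-one
Product: 6 (2S,3R)-3-ethenyl-5-oxooxolane-2-carbaldehyde
Conditions: Dess–Martin periodinane, NaHCO3, CH2Cl2, 0 °C to rt; used crude
Reagents that add atoms: none
Why: Dess–Martin oxidation under buffered, base-free conditions keeps the α-acyloxy aldehyde from epimerising at C6; the aldehyde is taken on at once.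

Step 5
Reactants: 7 4-chloro-1,1-dimethoxybutane
Product: 8 (4,4-dimethoxybutyl)triphenylphosphonium iodide
Conditions: PPh3, NaI, MeCN, reflux
Reagents that add atoms: triphenylphosphine, c1ccc(cc1)P(c1ccccc1)c1ccccc1; sodium iodide, [Na+].[I-]
Why: SN2 alkylation of the phosphine, with halide exchange making the more reactive iodide in the flask; the acetal is stable without acid.

Step 6
Reactants: 8 (4,4-dimethoxybutyl)triphenylphosphonium iodide; 9 ethyl formate
Product: 11 5,5-dimethoxy-2-(triphenylphosphoranylidene)pentanal, via phosphorus ylide 10 (not isolated)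
Conditions: KOtBu, THF, 0 °C; then HCO2Et, 0 °C to rt
Reagents that add atoms: ethyl formate (9), CCOC=O
Why: C-formylation of a non-stabilised ylide by a formate ester; the acidic formylphosphonium ion is deprotonated by the liberated ethoxide to the stabilised formyl ylide.

Step 7
Reactants: 6 (2S,3R)-3-ethenyl-5-oxooxolane-2-carbaldehyde; 11 5,5-dimethoxy-2-(triphenylphosphoranylidene)pentanal
Product: 12 (2E)-2-(3,3-dimethoxypropyl)-3-[(2S,3R)-3-ethenyl-5-oxooxolan-2-yl]prop-2-enal
Conditions: toluene, 60 °C
Reagents that add atoms: 5,5-dimethoxy-2-(triphenylphosphoranylidene)pentanal (11), COC(OC)CCC(C=O)=P(c1ccccc1)(c1ccccc1)c1ccccc1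
Why: Wittig reaction of a stabilised α-alkyl formyl ylide, which places the formyl group trans to the C6 substituent (E enal, the ring-cis C3/C6 arrangement); the ylide is too weakly basic to epimerise C6.

Step 8
Reactants: 12 (2E)-2-(3,3-dimethoxypropyl)-3-[(2S,3R)-3-ethenyl-5-oxooxolan-2-yl]prop-2-enal
Product: 13 (4R,5S)-4-ethenyl-5-[(1E)-2-(hydroxymethyl)-5,5-dimethoxypent-1-en-1-yl]oxolan-2-one
Conditions: NaBH4, CeCl3·7H2O, MeOH, −40 °C
Reagents that add atoms: none
Why: Luche 1,2-reduction of the enal to the C15 allylic alcohol; lactone and acetal are not reduced at this temperature.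

Step 9
Reactants: 13 (4R,5S)-4-ethenyl-5-[(1E)-2-(hydroxymethyl)-5,5-dimethoxypent-1-en-1-yl]oxolan-2-one
Product: 14 (4R,5S)-5-[(1E)-2-{[tert-butyl(diphenyl)silyl]oxymethyl}-5,5-dimethoxypent-1-en-1-yl]-4-ethenyloxolan-2-one
Conditions: TBDPSCl, imidazole, CH2Cl2, rt
Reagents that add atoms: tert-butyl(chloro)diphenylsilane, CC(C)(C)[Si](Cl)(c1ccccc1)c1ccccc1
Why: Silylation; this ether is chosen because it survives the acid of step 10, shields C4=C5 in step 15 and still leaves with fluoride at the end.

Step 10
Reactants: 14 (4R,5S)-5-[(1E)-2-{[tert-butyl(diphenyl)silyl]oxymethyl}-5,5-dimethoxypent-1-en-1-yl]-4-ethenyloxolan-2-one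
Product: 15 (4E)-4-{[tert-butyl(diphenyl)silyl]oxymethyl}-5-[(2S,3R)-3-ethenyl-5-oxooxolan-2-yl]pent-4-enal
Conditions: PPTS, acetone/H2O, 45 °C
Reagents that add atoms: water, O
Why: Acid-catalysed hydrolysis of a dimethyl acetal; the silyl ether and the allylic lactone tolerate this mild acid.

Step 11
Reactants: 15 (4E)-4-{[tert-butyl(diphenyl)silyl]oxymethyl}-5-[(2S,3R)-3-ethenyl-5-oxooxolan-2-yl]pent-4-enal; 16 methyl (triphenylphosphoranylidene)acetate
Product: 18 methyl (2Z,6E)-6-{[tert-butyl(diphenyl)silyl]oxymethyl}-7-[(2S,3R)-3-ethenyl-5-oxooxolan-2-yl]-2-iodohepta-2,6-dienoate, via iodo ylide 17 (not isolated)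
Conditions: 16, N-iodosuccinimide, K2CO3, CH2Cl2, −20 °C; then 15, −20 °C to rt
Reagents that add atoms: methyl (triphenylphosphoranylidene)acetate (16), COC(=O)C=P(c1ccccc1)(c1ccccc1)c1ccccc1; N-iodosuccinimide, O=C1CCC(=O)N1I
Why: Iodination of the stabilised ylide followed by Wittig reaction; the ester should end trans to the chain as usual for stabilised ylides, giving the (Z)-α-iodo enoate, and the iodinating agent is consumed before the olefin-bearing aldehyde is added.

Step 12
Reactants: 18 methyl (2Z,6E)-6-{[tert-butyl(diphenyl)silyl]oxymethyl}-7-[(2S,3R)-3-ethenyl-5-oxooxolan-2-yl]-2-iodohepta-2,6-dienoate; 19 tributyl(vinyl)stannane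
Product: 20 methyl (2E,6E)-6-{[tert-butyl(diphenyl)silyl]oxymethyl}-2-ethenyl-7-[(2S,3R)-3-ethenyl-5-oxooxolan-2-yl]hepta-2,6-dienoate
Conditions: Bu3SnCH=CH2, Pd2(dba)3 (cat.), AsPh3, CuI (cat.), NMP, rt
Reagents that add atoms: tributyl(vinyl)stannane (19), C=C[Sn](CCCC)(CCCC)CCCC
Why: Stille coupling with retention of olefin geometry; insertion of zerovalent palladium into the C–I bond at room temperature with the weak donor AsPh3 should be far faster than ionisation of the allylic C6–O lactone bond, and the chain cis to the new vinyl group disfavours the s-cis diene needed for Diels–Alder dimerisation.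

Step 13
Reactants: 20 methyl (2E,6E)-6-{[tert-butyl(diphenyl)silyl]oxymethyl}-2-ethenyl-7-[(2S,3R)-3-ethenyl-5-oxooxolan-2-yl]hepta-2,6-dienoate
Product: 21 methyl 15-[tert-butyl(diphenyl)silyl]oxygermacra-1(10),4,8-trien-12,6α-olid-14-oate (7αH; C1=C10, C4=C5 and C8=C9 all ring-cis)
Conditions: second-generation Grubbs catalyst RuCl2(H2IMes)(PCy3)(=CHPh) (10 mol %), toluene (0.001 M), 80 °C, argon sparge
Reagents that add atoms: none
Why: The ruthenium benzylidene exchanges onto the unhindered C7 vinyl group, the new alkylidene adds to the terminal CH=CH2 of the dienoate through a metallacyclobutane, and cycloreversion releases ethylene and forms C8=C9. The closest known reaction type is ring-closing ene–diene metathesis to medium-ring cis-cycloalkenes and cyclic 1,3-dienes. The ten-membered carbocycle is closed in the endo mode, with both olefin carbons ending up in the ring. No stereocentre is formed; the new olefin must be ring-cis, and the ring size together with the two existing ring-cis olefins and the trans lactone should leave no room for a trans double bond. Site selectivity rests on substitution: only the two monosubstituted olefins can enter the cycle, while trisubstituted C4=C5 and the trisubstituted, electron-poor C1=C10 are inert, which also blocks ring contraction through C1=C10. Closure should compete with oligomerisation because only two sp3 carbons lie between each pair of sp2 units, and a conformer with H6 and H7 eclipsing their olefins brings the two vinyl termini together without strain. High dilution and removal of ethylene support this.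

Step 14
Reactants: 21 methyl 15-[tert-butyl(diphenyl)silyl]oxygermacra-1(10),4,8-trien-12,6α-olid-14-oate
Product: 24 methyl 15-[tert-butyl(diphenyl)silyl]oxygermacra-1(10),4,8,11(13)-tetraen-12,6α-olid-14-oate, via Mannich base 22 (not isolated), via ammonium iodide 23 (not isolated)
Conditions: LiN(SiMe3)2, THF, −78 °C; CH2=NMe2+ I−, −78 to 0 °C; MeI, CH2Cl2/MeOH, rt; aq NaHCO3, rt
Reagents that add atoms: N,N-dimethylmethyleneiminium iodide, C=[N+](C)C.[I-]
Why: α-Methylenation by Mannich reaction of the lactone enolate, exhaustive methylation and E1cB elimination; the lactone α-CH2 is deprotonated faster than the γ-position of the trisubstituted enoate, and the temporary C11 centre (aminomethyl group anti to C8) is destroyed again.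

Step 15
Reactants: 24 methyl 15-[tert-butyl(diphenyl)silyl]oxygermacra-1(10),4,8,11(13)-tetraen-12,6α-olid-14-oate
Product: 25 methyl 15-[tert-butyl(diphenyl)silyl]oxy-8α,9α-dihydroxygermacra-1(10),4,11(13)-trien-12,6α-olid-14-oate (8R,9S)
Conditions: OsO4 (cat.), N-methylmorpholine N-oxide, acetone/H2O, 0 °C
Reagents that add atoms: osmium tetroxide (both oxygen atoms, restored by the N-oxide), O=[Os](=O)(=O)=O; N-methylmorpholine N-oxide, C[N+]1([O-])CCOCC1
Why: Catalytic syn-dihydroxylation, a concerted addition that avoids cationic transannular paths; C8=C9 is the only 1,2-disubstituted olefin not conjugated to a carbonyl, while C4=C5 is trisubstituted, flanked by two allylic C–O bonds and the bulky silyl ether, and C1=C10 and C11=C13 are acrylate-type. With H7 eclipsing the olefin, C6 and C4=C5 block the inner face, so both oxygens should arrive on the outer face, anti to C6 and cis to H7 (8α,9α, erythro).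

Step 16
Reactants: 25 methyl 15-[tert-butyl(diphenyl)silyl]oxy-8α,9α-dihydroxygermacra-1(10),4,11(13)-trien-12,6α-olid-14-oate
Product: 26 methyl 9β-acetoxy-15-[tert-butyl(diphenyl)silyl]oxy-8α-hydroxygermacra-1(10),4,11(13)-trien-12,6α-olid-14-oate (8R,9R)
Conditions: PPh3, DIAD (betaine preformed), AcOH, THF, 0 °C
Reagents that add atoms: acetic acid, CC(=O)O
Why: Mitsunobu reaction of a cis-diol: the diol is activated through its cyclic phosphorane and acetate displaces at the allylic carbon C9 with inversion, which sets 9β and differentiates the two oxygens in one step. The near-neutral medium avoids lactone migration to the free 8α-hydroxyl.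

Step 17
Reactants: 26 methyl 9β-acetoxy-15-[tert-butyl(diphenyl)silyl]oxy-8α-hydroxygermacra-1(10),4,11(13)-trien-12,6α-olid-14-oate
Product: 27 methyl 9β-acetoxy-15-[tert-butyl(diphenyl)silyl]oxy-8-oxogermacra-1(10),4,11(13)-trien-12,6α-olid-14-oate (9R)
Conditions: Dess–Martin periodinane, NaHCO3, CH2Cl2, 0 °C; used crude
Reagents that add atoms: none
Why: Dess–Martin oxidation of the secondary alcohol; the buffered, amine-free conditions should leave the acidic C9–H of the α-acetoxy ketone untouched.

Step 18
Reactants: 27 methyl 9β-acetoxy-15-[tert-butyl(diphenyl)silyl]oxy-8-oxogermacra-1(10),4,11(13)-trien-12,6α-olid-14-oate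
Product: 28 methyl 9β-acetoxy-15-[tert-butyl(diphenyl)silyl]oxy-8β-hydroxygermacra-1(10),4,11(13)-trien-12,6α-olid-14-oate (8S,9R)
Conditions: NaBH4, CeCl3·7H2O, MeOH, −78 °C; AcOH quench
Reagents that add atoms: none
Why: Luche reduction; hydride should reach the C8 carbonyl from the same exposed face that the osmium reagent used, so the hydrogen ends outside and the oxygen inside (8β, cis to the 9β-acetate and to C11). Low temperature and an acidic quench suppress acetyl migration and conjugate reduction of the exocyclic methylene.

Step 19
Reactants: 28 methyl 9β-acetoxy-15-[tert-butyl(diphenyl)silyl]oxy-8β-hydroxygermacra-1(10),4,11(13)-trien-12,6α-olid-14-oate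
Product: 29 methyl 9β-acetoxy-15-[tert-butyl(diphenyl)silyl]oxy-8β-(2-methylprop-2-enoyloxy)germacra-1(10),4,11(13)-trien-12,6α-olid-14-oate
Conditions: methacrylic anhydride, DMAP (cat.), pyridine, CH2Cl2, 0 °C
Reagents that add atoms: methacrylic anhydride, C=C(C)C(=O)OC(=O)C(C)=C
Why: Acylation with nucleophilic catalysis and retention at C8; a cold, weakly basic medium keeps acylation ahead of acetyl or lactone migration.

Step 20
Reactants: 29 methyl 9β-acetoxy-15-[tert-butyl(diphenyl)silyl]oxy-8β-(2-methylprop-2-enoyloxy)germacra-1(10),4,11(13)-trien-12,6α-olid-14-oate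
Product: 30 methyl 9β-acetoxy-15-hydroxy-8β-(2-methylprop-2-enoyloxy)germacra-1(10),4,11(13)-trien-12,6α-olid-14-oate (6R,7S,8S,9R; target)
Conditions: HF·pyridine, pyridine, THF, 0 °C to rt
Reagents that add atoms: none
Why: Fluoride cleavage of the primary allylic silyl ether under buffered acidic conditions, which leaves the three esters, the lactone and both Michael acceptors untouched.

## Compound list

1 | (S)-5-(hydroxymethyl)furan-2(5H)-one | O=C1O[C@@H](C=C1)CO | starting material
2 | (S)-5-{[tert-butyl(diphenyl)silyl]oxymethyl}furan-2(5H)-one | O=C1O[C@@H](C=C1)CO[Si](c2ccccc2)(c2ccccc2)C(C)(C)C | intermediate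
3 | vinylmagnesium bromide | C=C[Mg]Br | starting material
4 | (4R,5S)-5-{[tert-butyl(diphenyl)silyl]oxymethyl}-4-ethenyloxolan-2-one | C=C[C@H]1CC(=O)O[C@@H]1CO[Si](c2ccccc2)(c2ccccc2)C(C)(C)C | intermediate
5 | (4R,5S)-4-ethenyl-5-(hydroxymethyl)oxolan-2-one | C=C[C@H]1CC(=O)O[C@@H]1CO | intermediate
6 | (2S,3R)-3-ethenyl-5-oxooxolane-2-carbaldehyde | C=C[C@H]1CC(=O)O[C@@H]1C=O | intermediate
7 | 4-chloro-1,1-dimethoxybutane | ClCCCC(OC)OC | starting material
8 | (4,4-dimethoxybutyl)triphenylphosphonium iodide | COC(OC)CCC[P+](c1ccccc1)(c1ccccc1)c1ccccc1.[I-] | intermediate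
9 | ethyl formate | CCOC=O | starting material
10 | (4,4-dimethoxybutylidene)triphenylphosphorane | COC(OC)CCC=P(c1ccccc1)(c1ccccc1)c1ccccc1 | intermediate
11 | 5,5-dimethoxy-2-(triphenylphosphoranylidene)pentanal | COC(OC)CCC(C=O)=P(c1ccccc1)(c1ccccc1)c1ccccc1 | intermediate
12 | (2E)-2-(3,3-dimethoxypropyl)-3-[(2S,3R)-3-ethenyl-5-oxooxolan-2-yl]prop-2-enal | C=C[C@H]1CC(=O)O[C@@H]1/C=C(/C=O)CCC(OC)OC | intermediate
13 | (4R,5S)-4-ethenyl-5-[(1E)-2-(hydroxymethyl)-5,5-dimethoxypent-1-en-1-yl]oxolan-2-one | C=C[C@H]1CC(=O)O[C@@H]1/C=C(/CO)CCC(OC)OC | intermediate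
14 | (4R,5S)-5-[(1E)-2-{[tert-butyl(diphenyl)silyl]oxymethyl}-5,5-dimethoxypent-1-en-1-yl]-4-ethenyloxolan-2-one | C=C[C@H]1CC(=O)O[C@@H]1/C=C(/CO[Si](c2ccccc2)(c2ccccc2)C(C)(C)C)CCC(OC)OC | intermediate
15 | (4E)-4-{[tert-butyl(diphenyl)silyl]oxymethyl}-5-[(2S,3R)-3-ethenyl-5-oxooxolan-2-yl]pent-4-enal | C=C[C@H]1CC(=O)O[C@@H]1/C=C(/CO[Si](c2ccccc2)(c2ccccc2)C(C)(C)C)CCC=O | intermediate
16 | methyl (triphenylphosphoranylidene)acetate | COC(=O)C=P(c1ccccc1)(c1ccccc1)c1ccccc1 | starting material
17 | methyl iodo(triphenylphosphoranylidene)acetate | COC(=O)C(I)=P(c1ccccc1)(c1ccccc1)c1ccccc1 | intermediate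
18 | methyl (2Z,6E)-6-{[tert-butyl(diphenyl)silyl]oxymethyl}-7-[(2S,3R)-3-ethenyl-5-oxooxolan-2-yl]-2-iodohepta-2,6-dienoate | C=C[C@H]1CC(=O)O[C@@H]1/C=C(/CO[Si](c2ccccc2)(c2ccccc2)C(C)(C)C)CC/C=C(/C(=O)OC)I | intermediate
19 | tributyl(vinyl)stannane | C=C[Sn](CCCC)(CCCC)CCCC | starting material
20 | methyl (2E,6E)-6-{[tert-butyl(diphenyl)silyl]oxymethyl}-2-ethenyl-7-[(2S,3R)-3-ethenyl-5-oxooxolan-2-yl]hepta-2,6-dienoate | C=C[C@H]1CC(=O)O[C@@H]1/C=C(/CO[Si](c2ccccc2)(c2ccccc2)C(C)(C)C)CC/C=C(/C(=O)OC)C=C | intermediate
21 | methyl 15-[tert-butyl(diphenyl)silyl]oxygermacra-1(10),4,8-trien-12,6α-olid-14-oate (7αH, all ring olefins ring-cis) | C1/C=C(C(=O)OC)\C=C/[C@H]2CC(=O)O[C@@H]2/C=C(/CO[Si](c3ccccc3)(c3ccccc3)C(C)(C)C)C1 | intermediate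
22 | (11R)-13-(dimethylamino)-11,13-dihydro derivative of 24 (aminomethyl group anti to C8 on the lactone) | C1/C=C(C(=O)OC)\C=C/[C@H]2[C@H](CN(C)C)C(=O)O[C@@H]2/C=C(/CO[Si](c3ccccc3)(c3ccccc3)C(C)(C)C)C1 | intermediate
23 | N-methyl quaternary ammonium iodide of 22 | C1/C=C(C(=O)OC)\C=C/[C@H]2[C@H](C[N+](C)(C)C)C(=O)O[C@@H]2/C=C(/CO[Si](c3ccccc3)(c3ccccc3)C(C)(C)C)C1.[I-] | intermediate
24 | methyl 15-[tert-butyl(diphenyl)silyl]oxygermacra-1(10),4,8,11(13)-tetraen-12,6α-olid-14-oate | C1/C=C(C(=O)OC)\C=C/[C@H]2C(=C)C(=O)O[C@@H]2/C=C(/CO[Si](c3ccccc3)(c3ccccc3)C(C)(C)C)C1 | intermediate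
25 | methyl 15-[tert-butyl(diphenyl)silyl]oxy-8α,9α-dihydroxygermacra-1(10),4,11(13)-trien-12,6α-olid-14-oate (8R,9S) | O[C@@H]1[C@H]2C(=C)C(=O)O[C@@H]2/C=C(/CO[Si](c3ccccc3)(c3ccccc3)C(C)(C)C)CC/C=C(/C(=O)OC)[C@@H]1O | intermediate
26 | methyl 9β-acetoxy-15-[tert-butyl(diphenyl)silyl]oxy-8α-hydroxygermacra-1(10),4,11(13)-trien-12,6α-olid-14-oate (8R,9R) | O[C@@H]1[C@H]2C(=C)C(=O)O[C@@H]2/C=C(/CO[Si](c3ccccc3)(c3ccccc3)C(C)(C)C)CC/C=C(/C(=O)OC)[C@H]1OC(C)=O | intermediate
27 | methyl 9β-acetoxy-15-[tert-butyl(diphenyl)silyl]oxy-8-oxogermacra-1(10),4,11(13)-trien-12,6α-olid-14-oate (9R) | O=C1[C@H]2C(=C)C(=O)O[C@@H]2/C=C(/CO[Si](c3ccccc3)(c3ccccc3)C(C)(C)C)CC/C=C(/C(=O)OC)[C@H]1OC(C)=O | intermediate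
28 | methyl 9β-acetoxy-15-[tert-butyl(diphenyl)silyl]oxy-8β-hydroxygermacra-1(10),4,11(13)-trien-12,6α-olid-14-oate (8S,9R) | O[C@H]1[C@H]2C(=C)C(=O)O[C@@H]2/C=C(/CO[Si](c3ccccc3)(c3ccccc3)C(C)(C)C)CC/C=C(/C(=O)OC)[C@H]1OC(C)=O | intermediate
29 | methyl 9β-acetoxy-15-[tert-butyl(diphenyl)silyl]oxy-8β-(2-methylprop-2-enoyloxy)germacra-1(10),4,11(13)-trien-12,6α-olid-14-oate | C=C(C)C(=O)O[C@H]1[C@H]2C(=C)C(=O)O[C@@H]2/C=C(/CO[Si](c3ccccc3)(c3ccccc3)C(C)(C)C)CC/C=C(/C(=O)OC)[C@H]1OC(C)=O | intermediate
30 | methyl 9β-acetoxy-15-hydroxy-8β-(2-methylprop-2-enoyloxy)germacra-1(10),4,11(13)-trien-12,6α-olid-14-oate (6R,7S,8S,9R) | C=C(C)C(=O)O[C@H]1[C@H]2C(=C)C(=O)O[C@@H]2/C=C(/CO)CC/C=C(/C(=O)OC)[C@H]1OC(C)=O | target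

## Step count and least certain steps

Total: 20 steps. Longest linear sequence: 18 steps (steps 1–4 and 7–20, from 1); steps 5 and 6 prepare ylide 11.

**Step 13 (key step).** Intermolecular metathesis may overtake ring closure and give cyclic dimers and oligomers, because a ten-membered ring closes slowly. The catalyst may also be held back after loading onto the diene terminus, where the neighbouring ester can chelate the resulting vinyl carbene. Fallback, from aldehyde 15 back to 21: 15 is treated with the lithium dienolate of methyl but-3-enoate (from methyl crotonate and LiN(iPr)2), which adds through its α-carbon and gives the β-hydroxy α-vinyl ester F1 (both C1/C10 epimers serve). Ring closure of F1 with the same second-generation Grubbs catalyst RuCl2(H2IMes)(PCy3)(=CHPh) then joins two isolated, electron-neutral vinyl groups to the ten-membered hydroxy ester F2. Mesylation to the mesylate F3 and elimination with DBU introduce C1=C10 after the ring exists and return to 21. The price is that C1=C10 geometry is then set by the ring and not beforehand.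

**Step 16.** Acetate may attack C1 with allylic transposition (SN2′) instead of C9, since the C9 alcohol sits next to the α-carbon of an enoate, or the displacement may be slow because the backside of C9 points over the ring. Fallback, from tetraene 24 to hydroxy acetate 28, bypassing steps 15–18: Woodward cis-hydroxylation (I2, AgOAc, wet AcOH). The iodonium ion forms on the outer face and acetate opens it from inside to the trans iodo acetate F6. The neighbouring acetate then displaces iodide with silver assistance, and hydrolysis of the resulting acetoxonium ion leaves both oxygens on the β-face as the cis hydroxy acetate 28, after equilibration of the acetyl position if needed. This is held in reserve because iodonium formation at C4=C5 and transannular capture are conceivable.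

**Step 15.** The exocyclic methylene or C4=C5 may be osmylated as well, because four olefins compete and the desired one is part of a cross-conjugated diene. Fallback, from 21 to diol 25: step 14 is stopped at the Mannich base 22, which is isolated, so that no acrylate-type methylene is present during osmylation. Dihydroxylation of 22 under the same conditions gives the amino diol F4. Methylation with MeI to the ammonium iodide F5 and elimination with aqueous NaHCO3 then unveil the methylene group and return to 25.

**Step 18.** Hydride delivery may show poor facial selectivity if the C9 acetate rather than the ring dictates the approach. The acetyl group may also migrate to the new cis-hydroxyl, and the ketone may enolise towards C9 beforehand. Fallback, from hydroxy acetate 26 directly to diester 29, without 27 and 28: Mitsunobu esterification of the 8α-alcohol with methacrylic acid (PPh3, DIAD, toluene), which inverts C8 and installs the methacrylate in one operation. It is second choice because the trans acetate at C9 could participate.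

## Further compounds

F1 | step 13 | methyl 2-ethenyl-3-hydroxy-7-{[tert-butyl(diphenyl)silyl]oxymethyl}-8-[(2S,3R)-3-ethenyl-5-oxooxolan-2-yl]oct-7-enoate (7E; mixture of epimers at C2 and C3 of the chain) | C=C[C@H]1CC(=O)O[C@@H]1/C=C(/CO[Si](c2ccccc2)(c2ccccc2)C(C)(C)C)CCC(O)C(C=C)C(=O)OC
F2 | step 13 | methyl 15-[tert-butyl(diphenyl)silyl]oxy-1-hydroxygermacra-4,8-dien-12,6α-olid-14-oate (ring-cis olefins; epimers at C1 and C10) | C1C(O)C(C(=O)OC)/C=C\[C@H]2CC(=O)O[C@@H]2/C=C(/CO[Si](c3ccccc3)(c3ccccc3)C(C)(C)C)C1
F3 | step 13 | 1-O-methanesulfonate of F2 | C1C(OS(C)(=O)=O)C(C(=O)OC)/C=C\[C@H]2CC(=O)O[C@@H]2/C=C(/CO[Si](c3ccccc3)(c3ccccc3)C(C)(C)C)C1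
F4 | step 15 | (11R)-13-(dimethylamino)-11,13-dihydro derivative of diol 25 | O[C@@H]1[C@H]2[C@H](CN(C)C)C(=O)O[C@@H]2/C=C(/CO[Si](c3ccccc3)(c3ccccc3)C(C)(C)C)CC/C=C(/C(=O)OC)[C@@H]1O
F5 | step 15 | N-methyl quaternary ammonium iodide of F4 | O[C@@H]1[C@H]2[C@H](C[N+](C)(C)C)C(=O)O[C@@H]2/C=C(/CO[Si](c3ccccc3)(c3ccccc3)C(C)(C)C)CC/C=C(/C(=O)OC)[C@@H]1O.[I-]
F6 | step 16 | methyl 9β-acetoxy-15-[tert-butyl(diphenyl)silyl]oxy-8α-iodogermacra-1(10),4,11(13)-trien-12,6α-olid-14-oate | I[C@@H]1[C@H]2C(=C)C(=O)O[C@@H]2/C=C(/CO[Si](c3ccccc3)(c3ccccc3)C(C)(C)C)CC/C=C(/C(=O)OC)[C@H]1OC(C)=O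
F0 | step 18 | none | none
A1 | alternative 1 | ring seco-acid: 14-methyl ester of 15-(tert-butyldimethylsilyloxy)-8β,9β-(isopropylidenedioxy)germacra-1(10),4,11(13)-triene-12,14-dioic acid (C6 is CH2) | CC1(C)O[C@H]2[C@@H](C(=C)C(=O)O)C/C=C(/CO[Si](C)(C)C(C)(C)C)CC/C=C(/C(=O)OC)[C@H]2O1
A2 | alternative 1 | trans α-methylene lactone with C8,C9 acetonide and C15 silyl ether | CC1(C)O[C@H]2[C@H]3C(=C)C(=O)O[C@@H]3/C=C(/CO[Si](C)(C)C(C)(C)C)CC/C=C(/C(=O)OC)[C@H]2O1
A3 | alternative 2 | eight-membered trimethylsilyl enol ether (C9=C2) with 8β-silyloxy group and trans lactone | CC(C)(C)[Si](C)(C)O[C@H]1[C@H]2CC(=O)O[C@@H]2/C=C(/CO[Si](C)(C)C(C)(C)C)C/C=C1/O[Si](C)(C)C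
A4 | alternative 2 | ten-membered C9 ketone with C1=C10 enoate | CC(C)(C)[Si](C)(C)O[C@H]1[C@H]2CC(=O)O[C@@H]2/C=C(/CO[Si](C)(C)C(C)(C)C)CC/C=C(/C(=O)OC)C1=O
A5 | alternative 3 | open-chain bis-allylic dibromide (bromides at C2 and C3) with C8,C9 acetonide and trans lactone | BrC/C=C(/C(=O)OC)[C@H]1OC(C)(C)O[C@H]1[C@H]2CC(=O)O[C@@H]2/C=C(/CO[Si](C)(C)C(C)(C)C)CBr
A6 | alternative 3 | ten-membered lactone with C8,C9 acetonide, lacking the C13 methylene | CC1(C)O[C@H]2[C@H]3CC(=O)O[C@@H]3/C=C(/CO[Si](C)(C)C(C)(C)C)CC/C=C(/C(=O)OC)[C@H]2O1
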